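**Retrosynthetic overview**

1. Numbering (botcinin skeleton): C1 lactone C=O, C2 (Me), C3 (OAc), C4 (Me, quaternary, pyran O), C5 (ring-fusion CH, lactone O), C6 (Me), C7 (O-acyl), C8 (Me, pyran O). Last bonds: the (Z)-4-oxodec-2-enoate on O7 by Still–Gennari olefination of an O7 phosphonoacetate; C2 and C3 by syn-hydrogenation of a bicyclic β-keto-δ-lactone, then acetylation.
2. Key disconnection: C4–C5 (aldol) and C1–C2 (Claisen-type C-acylation) are made in one guanidine-mediated relay from an acyclic keto-aldehyde, with C1 supplied by diphenyl carbonate.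
3. Feature used: with C3 at the ketone level, the lactone ring C5–O–C1–C2–C3–C4 is a ketone whose two α-carbons are both enolisable (C4, which carries the pyran oxygen and a methyl, and C2). They face an aldehyde carbon (C5) and a carbonyl carbon (C1) joined through the C5 oxygen; ring size lets only C4 reach C5 and afterwards only C2 reach C1.
4. Ring order: tetrahydropyran (O, C8, C7, C6, C5, C4) first, δ-lactone (C5, O, C1, C2, C3, C4) second, in the same flask.
5. Keto-aldehyde: C8 from (S)-but-3-en-2-ol, the C8–O–C4 ether by Williamson alkylation and Weinreb ketone synthesis, C6/C7 by substrate-controlled (Z)-crotylboration, two ozonolyses.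

Key step: step 7

Remark: the side chain is taken as the (Z)-4-oxodec-2-enoate written in the SMILES; compounds 3 to 8 are carried as mixtures of both epimers at the future C4, which becomes a planar enol(ate) carbon in step 7.

**Route**

Step 1
Reactants: 1 (S)-but-3-en-2-ol; 2 2-bromo-N-methoxy-N-methylpropanamide (racemic)
Product: 3 2-[(2S)-but-3-en-2-yloxy]-N-methoxy-N-methylpropanamide
Conditions: NaH, Bu4NI (cat.), THF, 0 to 23 °C
Reagents that add atoms: none
Why: Williamson ether synthesis: the sodium alkoxide of 1 displaces bromide from the activated α-bromo amide in an SN2 reaction, which leaves the C8 stereocentre untouched and forms the future C4 as both epimers (irrelevant, see step 7).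

Step 2
Reactants: 3 2-[(2S)-but-3-en-2-yloxy]-N-methoxy-N-methylpropanamide
Product: 4 2-[(2S)-but-3-en-2-yloxy]pentan-3-one
Conditions: EtMgBr, THF, 0 °C; then 1 M HCl
Reagents that add atoms: ethylmagnesium bromide, CC[Mg]Br
Why: Weinreb ketone synthesis: the magnesium chelate of the tetrahedral adduct survives until acidic work-up, so a single ethyl group is delivered and the ketone (C3, with C2 and its methyl) results without over-addition.

Step 3
Reactants: 4 2-[(2S)-but-3-en-2-yloxy]pentan-3-one
Product: 5 (2S)-2-[(3-oxopentan-2-yl)oxy]propanal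
Conditions: O3, CH2Cl2, −78 °C; then PPh3, −78 to 23 °C
Reagents that add atoms: ozone, [O-][O+]=O
Why: Ozonolysis with reductive work-up (Criegee mechanism) cleaves the only alkene to the α-alkoxy aldehyde (C7), which is used at once to keep C8 from epimerising.

Step 4
Reactants: 5 (2S)-2-[(3-oxopentan-2-yl)oxy]propanal
Product: 6 2-{[(2S,3R,4S)-3-hydroxy-4-methylhex-5-en-2-yl]oxy}pentan-3-one
Conditions: (Z)-crotylboronic acid pinacol ester, toluene, −78 to 23 °C; aqueous NaHCO3 work-up
Reagents that add atoms: (Z)-crotylboronic acid pinacol ester, C/C=C\CB1OC(C)(C)C(C)(C)O1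
Why: Allylboration through a closed chair transition state: the (Z)-crotyl geometry sets the C6 methyl syn to the new C7 hydroxyl, the C8 alkoxy stereocentre directs attack to the Felkin–Anh/Cornforth face (7,8-anti), and the boronate adds to the aldehyde but not to the ketone.

Step 5
Reactants: 6 2-{[(2S,3R,4S)-3-hydroxy-4-methylhex-5-en-2-yl]oxy}pentan-3-one
Product: 7 2-{[(2S,3R,4S)-3-[(tert-butyldimethylsilyl)oxy]-4-methylhex-5-en-2-yl]oxy}pentan-3-one
Conditions: TBSOTf, 2,6-lutidine, CH2Cl2, −78 to 0 °C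
Reagents that add atoms: tert-butyldimethylsilyl trifluoromethanesulfonate, CC(C)(C)[Si](C)(C)OS(=O)(=O)C(F)(F)F
Why: Silyl ether formation with a silyl triflate and a hindered pyridine base protects the C7 hydroxyl at low temperature, where the ketone is not converted into an enol silane.

Step 6
Reactants: 7 2-{[(2S,3R,4S)-3-[(tert-butyldimethylsilyl)oxy]-4-methylhex-5-en-2-yl]oxy}pentan-3-one
Product: 8 (2R,3R,4S)-3-[(tert-butyldimethylsilyl)oxy]-2-methyl-4-[(3-oxopentan-2-yl)oxy]pentanal
Conditions: O3, CH2Cl2, −78 °C; then PPh3, −78 to 23 °C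
Reagents that add atoms: ozone, [O-][O+]=O
Why: Ozonolysis with reductive work-up (Criegee mechanism) turns the vinyl group into the C5 aldehyde without touching the silyl ether or the ketone.

Step 7
Reactants: 8 (2R,3R,4S)-3-[(tert-butyldimethylsilyl)oxy]-2-methyl-4-[(3-oxopentan-2-yl)oxy]pentanal
Product: 11 (4aS,6S,7R,8S,8aS)-7-[(tert-butyldimethylsilyl)oxy]-3,4a,6,8-tetramethyl-6,7,8,8a-tetrahydropyrano[3,2-b]pyran-2,4(3H,4aH)-dione, via aldol 9 (not isolated), via phenyl carbonate 10 (not isolated)
Conditions: TBD (1,5,7-triazabicyclo[4.4.0]dec-5-ene, 0.1 equiv), THF, 0 °C; then (PhO)2CO (1.2 equiv) and TBD (2.5 equiv), 0 to 40 °C, same flask; aqueous citric acid work-up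
Reagents that add atoms: diphenyl carbonate, O=C(Oc1ccccc1)Oc1ccccc1
Why: Proposed new method: a guanidine relay in which TBD (a) catalyses the reversible aldol addition of the C4 enol(ate) of the α-alkoxy ketone to the C5 aldehyde (6-(enolexo)-exo-trig closure of the tetrahydropyran; closest precedent: TBD-catalysed enolexo aldolisation of keto-aldehydes), (b) passes the carbonyl of diphenyl carbonate to the new C5 hydroxyl through N-acyl-TBD (guanidine-catalysed transcarbonation) and (c) as stoichiometric base lets the only remaining enolisable carbon, C2, attack that aryl carbonate with loss of phenoxide (6-exo-trig Claisen/Dieckmann-type closure of the δ-lactone; closest precedents: base-mediated cyclisation of keto carbonates to β-keto lactones and amidine-catalysed O-to-C carboxyl transfer of enol carbonates). Stage (a) is reversible and is run first with catalytic TBD, stage (b) acylates only the secondary C5 hydroxyl, and stage (c) is pulled through by deprotonation of the β-keto lactone (pKa about 11), so the epimeric mixture at C4, an epimerised C6, any enol carbonate from O-acylation and the reversible aldol of the aldehyde enolate onto the ketone should all drain into one product. Regioselectivity rests on ring size: of the two ketone α-carbons only C4 can reach C5 through a six-membered transition state (C2 would close an eight-membered ring), and once C4 is quaternary only C2 can enolise toward C1. C5 and C4 are set in a chair transition state that keeps the C8 methyl, the C7 silyloxy group and the C6 methyl equatorial; the aldehyde oxygen and the larger acyl-enolate arm of C4 also sit equatorial in a closed, TBD-H+ bridged (trans-decalin-like) array, which leaves the C4 methyl axial and gives the trans ring fusion. The C2 centre formed here is enolisable and is fixed only in step 8.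

Step 8
Reactants: 11 (4aS,6S,7R,8S,8aS)-7-[(tert-butyldimethylsilyl)oxy]-3,4a,6,8-tetramethyl-6,7,8,8a-tetrahydropyrano[3,2-b]pyran-2,4(3H,4aH)-dione
Product: 12 (3R,4S,4aR,6S,7R,8S,8aS)-7-[(tert-butyldimethylsilyl)oxy]-4-hydroxy-3,4a,6,8-tetramethylhexahydropyrano[3,2-b]pyran-2(3H)-one
Conditions: H2 (50 bar), Raney Ni, EtOAc, 23 °C
Reagents that add atoms: none
Why: Heterogeneous syn-hydrogenation of the enol tautomer (C2=C3) of a cyclic β-keto-δ-lactone: both hydrogens are delivered to the face opposite the axial C4 methyl, which sets C2 (methyl) and C3 (hydroxyl) cis to each other and to the C4 methyl.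

Step 9
Reactants: 12 (3R,4S,4aR,6S,7R,8S,8aS)-7-[(tert-butyldimethylsilyl)oxy]-4-hydroxy-3,4a,6,8-tetramethylhexahydropyrano[3,2-b]pyran-2(3H)-one
Product: 13 (3R,4S,4aS,6S,7R,8S,8aS)-7-[(tert-butyldimethylsilyl)oxy]-3,4a,6,8-tetramethyl-2-oxooctahydropyrano[3,2-b]pyran-4-yl acetate
Conditions: Ac2O, pyridine, DMAP (cat.), CH2Cl2, 0 to 23 °C
Reagents that add atoms: acetic anhydride, CC(=O)OC(C)=O
Why: DMAP-catalysed acylation of the hindered secondary C3 hydroxyl under mildly basic conditions that should not enolise the lactone at C2.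

Step 10
Reactants: 13 (3R,4S,4aS,6S,7R,8S,8aS)-7-[(tert-butyldimethylsilyl)oxy]-3,4a,6,8-tetramethyl-2-oxooctahydropyrano[3,2-b]pyran-4-yl acetate
Product: 14 (3R,4S,4aS,6S,7R,8R,8aS)-7-hydroxy-3,4a,6,8-tetramethyl-2-oxooctahydropyrano[3,2-b]pyran-4-yl acetate
Conditions: HF·pyridine, THF, 0 to 23 °C
Reagents that add atoms: none
Why: Fluoride-mediated cleavage of the Si–O bond with buffered HF frees the C7 hydroxyl, while acetate and lactone are stable to these mildly acidic conditions.

Step 11
Reactants: 15 methyl 2-[bis(2,2,2-trifluoroethoxy)phosphoryl]acetate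
Product: 16 2-[bis(2,2,2-trifluoroethoxy)phosphoryl]acetic acid
Conditions: LiOH·H2O (1.05 equiv), THF/H2O, 0 °C; then 1 M HCl
Reagents that add atoms: lithium hydroxide, [Li+].[OH-]
Why: Saponification with one equivalent of hydroxide at 0 °C, where the activated carboxylic methyl ester is expected to be cleaved before the phosphonate esters.

Step 12
Reactants: 14 (3R,4S,4aS,6S,7R,8R,8aS)-7-hydroxy-3,4a,6,8-tetramethyl-2-oxooctahydropyrano[3,2-b]pyran-4-yl acetate; 16 2-[bis(2,2,2-trifluoroethoxy)phosphoryl]acetic acid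
Product: 17 (3R,4S,4aS,6S,7R,8R,8aS)-4-(acetyloxy)-3,4a,6,8-tetramethyl-2-oxooctahydropyrano[3,2-b]pyran-7-yl 2-[bis(2,2,2-trifluoroethoxy)phosphoryl]acetate
Conditions: DCC, DMAP (cat.), CH2Cl2, 0 to 23 °C
Reagents that add atoms: none
Why: Steglich esterification: the carbodiimide-activated acid acylates the equatorial C7 hydroxyl with DMAP as acyl-transfer catalyst, without strong base.

Step 13
Reactants: 18 octane-1,2-diol (racemic)
Product: 19 2-oxooctanal
Conditions: IBX (2.5 equiv), DMSO, 23 °C
Reagents that add atoms: none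
Why: IBX oxidation of a 1,2-diol, which oxidises both carbinols to the 1,2-dicarbonyl stage without C–C cleavage; the keto-aldehyde is used crude.

Step 14
Reactants: 17 (3R,4S,4aS,6S,7R,8R,8aS)-4-(acetyloxy)-3,4a,6,8-tetramethyl-2-oxooctahydropyrano[3,2-b]pyran-7-yl 2-[bis(2,2,2-trifluoroethoxy)phosphoryl]acetate; 19 2-oxooctanal
Product: 20 Botcinin J
Conditions: KN(SiMe3)2 (1.0 equiv), 18-crown-6, THF, −78 °C; then 19
Reagents that add atoms: none
Why: Still–Gennari variant of the Horner–Wadsworth–Emmons olefination: the potassium anion of the bis(trifluoroethyl) phosphonate adds to the more electrophilic aldehyde carbon of 19 and the adduct eliminates fast and kinetically to the (Z)-enoate; the single equivalent of base is consumed by the phosphonate, so C2 is not enolised.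

**Compound list**

1 | (S)-but-3-en-2-ol | C[C@H](O)C=C | starting material
2 | 2-bromo-N-methoxy-N-methylpropanamide (racemic) | CC(Br)C(=O)N(C)OC | starting material
3 | 2-[(2S)-but-3-en-2-yloxy]-N-methoxy-N-methylpropanamide (both epimers at the amide α-carbon) | C[C@H](OC(C)C(=O)N(C)OC)C=C | intermediate
4 | 2-[(2S)-but-3-en-2-yloxy]pentan-3-one (both epimers at C2 of the pentanone) | C[C@H](OC(C)C(=O)CC)C=C | intermediate
5 | (2S)-2-[(3-oxopentan-2-yl)oxy]propanal | C[C@H](OC(C)C(=O)CC)C=O | intermediate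
6 | 2-{[(2S,3R,4S)-3-hydroxy-4-methylhex-5-en-2-yl]oxy}pentan-3-one | C[C@H](OC(C)C(=O)CC)[C@H](O)[C@@H](C)C=C | intermediate
7 | 2-{[(2S,3R,4S)-3-[(tert-butyldimethylsilyl)oxy]-4-methylhex-5-en-2-yl]oxy}pentan-3-one | C[C@H](OC(C)C(=O)CC)[C@H](O[Si](C)(C)C(C)(C)C)[C@@H](C)C=C | intermediate
8 | (2R,3R,4S)-3-[(tert-butyldimethylsilyl)oxy]-2-methyl-4-[(3-oxopentan-2-yl)oxy]pentanal | C[C@H](OC(C)C(=O)CC)[C@H](O[Si](C)(C)C(C)(C)C)[C@@H](C)C=O | intermediate
9 | 1-[(2S,3S,4S,5R,6S)-5-[(tert-butyldimethylsilyl)oxy]-3-hydroxy-2,4,6-trimethyloxan-2-yl]propan-1-one (aldol, not isolated) | CC(C)(C)[Si](C)(C)O[C@@H]1[C@@H](C)[C@H](O)[C@@](C)(C(=O)CC)O[C@H]1C | intermediate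
10 | (2S,3S,4S,5R,6S)-5-[(tert-butyldimethylsilyl)oxy]-2,4,6-trimethyl-2-propanoyloxan-3-yl phenyl carbonate (not isolated) | CC(C)(C)[Si](C)(C)O[C@@H]1[C@@H](C)[C@H](OC(=O)Oc2ccccc2)[C@@](C)(C(=O)CC)O[C@H]1C | intermediate
11 | (4aS,6S,7R,8S,8aS)-7-[(tert-butyldimethylsilyl)oxy]-3,4a,6,8-tetramethyl-6,7,8,8a-tetrahydropyrano[3,2-b]pyran-2,4(3H,4aH)-dione (C3 epimers, partly as the 4-hydroxy enol) | CC(C)(C)[Si](C)(C)O[C@@H]1[C@@H](C)[C@@H]2OC(=O)C(C)C(=O)[C@@]2(C)O[C@H]1C | intermediate
12 | (3R,4S,4aR,6S,7R,8S,8aS)-7-[(tert-butyldimethylsilyl)oxy]-4-hydroxy-3,4a,6,8-tetramethylhexahydropyrano[3,2-b]pyran-2(3H)-one | CC(C)(C)[Si](C)(C)O[C@@H]1[C@@H](C)[C@@H]2OC(=O)[C@H](C)[C@H](O)[C@@]2(C)O[C@H]1C | intermediate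
13 | (3R,4S,4aS,6S,7R,8S,8aS)-7-[(tert-butyldimethylsilyl)oxy]-3,4a,6,8-tetramethyl-2-oxooctahydropyrano[3,2-b]pyran-4-yl acetate | CC(C)(C)[Si](C)(C)O[C@@H]1[C@@H](C)[C@@H]2OC(=O)[C@H](C)[C@H](OC(C)=O)[C@@]2(C)O[C@H]1C | intermediate
14 | (3R,4S,4aS,6S,7R,8R,8aS)-7-hydroxy-3,4a,6,8-tetramethyl-2-oxooctahydropyrano[3,2-b]pyran-4-yl acetate | O[C@@H]1[C@@H](C)[C@@H]2OC(=O)[C@H](C)[C@H](OC(C)=O)[C@@]2(C)O[C@H]1C | intermediate
15 | methyl 2-[bis(2,2,2-trifluoroethoxy)phosphoryl]acetate | COC(=O)CP(=O)(OCC(F)(F)F)OCC(F)(F)F | starting material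
16 | 2-[bis(2,2,2-trifluoroethoxy)phosphoryl]acetic acid | OC(=O)CP(=O)(OCC(F)(F)F)OCC(F)(F)F | intermediate
17 | (3R,4S,4aS,6S,7R,8R,8aS)-4-(acetyloxy)-3,4a,6,8-tetramethyl-2-oxooctahydropyrano[3,2-b]pyran-7-yl 2-[bis(2,2,2-trifluoroethoxy)phosphoryl]acetate | O=C(CP(=O)(OCC(F)(F)F)OCC(F)(F)F)O[C@@H]1[C@@H](C)[C@@H]2OC(=O)[C@H](C)[C@H](OC(C)=O)[C@@]2(C)O[C@H]1C | intermediate
18 | octane-1,2-diol (racemic) | CCCCCCC(O)CO | starting material
19 | 2-oxooctanal | CCCCCCC(=O)C=O | intermediate
20 | Botcinin J, (3R,4S,4aS,6S,7R,8R,8aS)-4-(acetyloxy)-3,4a,6,8-tetramethyl-2-oxooctahydropyrano[3,2-b]pyran-7-yl (2Z)-4-oxodec-2-enoate | CCCCCCC(=O)/C=C\C(=O)O[C@@H]1[C@@H](C)[C@@H]2OC(=O)[C@H](C)[C@H](OC(C)=O)[C@@]2(C)O[C@H]1C | target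

**Step count and risks**

Total step count: 14. Longest linear sequence: 12 (steps 1 to 10, 12 and 14).

Three steps most likely to fail:

- **Step 7 (proposed new method).** The guanidine may not drive the last C-acylation, so that the sequence stalls at the carbonate stage. Loss of the C7 silyloxy group by β-elimination from the aldehyde enolate, or closure through the other chair (C4 epimer, cis ring fusion), may also compete. The fallback uses known reactions only. It sets out from keto-aldehyde 8: the TBD-catalysed aldol (0.1 equiv, THF, 0 °C) is stopped after its first stage and the aldol 9 is isolated. Treatment of 9 with 1,1'-carbonyldiimidazole (THF, 23 °C) should give (2S,3S,4S,5R,6S)-5-[(tert-butyldimethylsilyl)oxy]-2,4,6-trimethyl-2-propanoyloxan-3-yl 1H-imidazole-1-carboxylate F1. F1 is then cyclised with LiN(SiMe3)2 (2.2 equiv, THF, −78 to 0 °C; Claisen/Dieckmann-type acylation of the ketone enolate by the acyl imidazole), which returns to the route at β-keto lactone 11.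

- **Step 8.** Hydrogenation of the hindered, tetrasubstituted enol may be slow or poorly face-selective, or the C3–O bond may be lost by hydrogenolysis. The fallback sets out from 11: O-acetylation of the enol (Ac2O, Et3N, DMAP, CH2Cl2, 0 °C) should give (4aS,6S,7R,8S,8aS)-7-[(tert-butyldimethylsilyl)oxy]-3,4a,6,8-tetramethyl-2-oxo-2,4a,6,7,8,8a-hexahydropyrano[3,2-b]pyran-4-yl acetate F2, which cannot be deprotonated and already carries the final acetate. Hydrogenation of F2 over Rh/Al2O3 (H2, EtOAc), again from the face opposite the C4 methyl, returns to the route at acetate 13 and bypasses 12.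

- **Step 14.** Z selectivity may erode, or the enedione may isomerise from Z to E under the basic olefination conditions. The fallback sets out from alcohol 14: esterification with (Z)-3-iodoacrylic acid (DCC, DMAP cat., CH2Cl2, −20 °C) should give (3R,4S,4aS,6S,7R,8R,8aS)-4-(acetyloxy)-3,4a,6,8-tetramethyl-2-oxooctahydropyrano[3,2-b]pyran-7-yl (2Z)-3-iodoprop-2-enoate F3. Carbonylative Suzuki–Miyaura coupling of F3 with B-hexyl-9-borabicyclo[3.3.1]nonane (from hex-1-ene and 9-BBN-H), CO (1 atm), Pd(PPh3)4 and K3PO4 inserts the ketone carbonyl with retention of the alkene geometry and arrives directly at target 20.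

Further compounds
F1 | step 7 | (2S,3S,4S,5R,6S)-5-[(tert-butyldimethylsilyl)oxy]-2,4,6-trimethyl-2-propanoyloxan-3-yl 1H-imidazole-1-carboxylate | CC(C)(C)[Si](C)(C)O[C@@H]1[C@@H](C)[C@H](OC(=O)n2ccnc2)[C@@](C)(C(=O)CC)O[C@H]1C
F2 | step 8 | (4aS,6S,7R,8S,8aS)-7-[(tert-butyldimethylsilyl)oxy]-3,4a,6,8-tetramethyl-2-oxo-2,4a,6,7,8,8a-hexahydropyrano[3,2-b]pyran-4-yl acetate | CC(C)(C)[Si](C)(C)O[C@@H]1[C@@H](C)[C@@H]2OC(=O)C(C)=C(OC(C)=O)[C@@]2(C)O[C@H]1C
F3 | step 14 | (3R,4S,4aS,6S,7R,8R,8aS)-4-(acetyloxy)-3,4a,6,8-tetramethyl-2-oxooctahydropyrano[3,2-b]pyran-7-yl (2Z)-3-iodoprop-2-enoate | I/C=C\C(=O)O[C@@H]1[C@@H](C)[C@@H]2OC(=O)[C@H](C)[C@H](OC(C)=O)[C@@]2(C)O[C@H]1C
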